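**Retrosynthetic overview**

1. Target 14 ⇐ tertiary vinyl carbinol 13 (SN2' bromination with PBr3 builds the (Z)-bromoethylidene) ⇐ hydroxy ketone 11 (vinyl addition, acetylation) ⇐ ketone 9 (Rubottom hydroxylation).
2. Ketone 9 ⇐ acyclic enone 6: the only ring is closed by a 6-endo radical cyclisation that joins the ring CH2 to the CHBr carbon and brings in the neopentyl secondary bromide, which substitution chemistry cannot deliver.
3. Enabling feature: in 6 the CHBr2 carbon C-6 on the quaternary C-5 gives an α-bromoalkyl radical, and the vinyl ketone C-1=C-2–C-3(=O) has its carbonyl carbon inside the forming six-membered ring, so the radical attacks the terminal C-1.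
4. Enone 6 ⇐ (S)-α-chloroaldehyde 4 (vinyl addition, oxidation) ⇐ aldehyde 3 (organocatalytic α-chlorination, the only reagent-controlled stereocentre) ⇐ gem-dibromide 2 ⇐ 2,2-dimethylpent-4-enal 1.
5. Stereochemical relay: Cl → Br (cyclisation transition state), Cl → O (face of enol ether oxidation), ring conformation → alkene geometry.

Key step: step 6

Assumption: the (2R,5R)-enantiomer of 2,5-diphenylpyrrolidine is taken to give the (2S)-chloroaldehyde; if the sense of induction on this β-quaternary aldehyde is the opposite, the (2S,5S)-catalyst is used and nothing else changes.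

Step 1
Reactants: 1 2,2-dimethylpent-4-enal
Product: 2 5,5-dibromo-4,4-dimethylpent-1-ene
Conditions: P(OPh)3, Br2, CH2Cl2, −78 °C; then 1, Et3N (0.2 equiv), −78 °C to rt
Reagents that add atoms: bromine, BrBr
Why: Deoxygenative gem-dibromination of an aldehyde by the preformed phosphite–bromine adduct should work because the aldehyde has no α-hydrogen (no enolisation, no vinyl bromide) and no free Br2 is present when the alkene is added.

Step 2
Reactants: 2 5,5-dibromo-4,4-dimethylpent-1-ene
Product: 3 4,4-dibromo-3,3-dimethylbutanal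
Conditions: O3, CH2Cl2, −78 °C; then Me2S, rt
Reagents that add atoms: ozone, [O-][O+]=O
Why: Ozonolysis with reductive work-up cleaves the only alkene and leaves the geminal dibromide untouched.

Step 3
Reactants: 3 4,4-dibromo-3,3-dimethylbutanal
Product: 4 (2S)-4,4-dibromo-2-chloro-3,3-dimethylbutanal
Conditions: N-chlorosuccinimide, (2R,5R)-2,5-diphenylpyrrolidine (10 mol%), CH2Cl2, 0 °C to rt; pentane trituration, used crude
Reagents that add atoms: N-chlorosuccinimide, O=C1CCC(=O)N1Cl
Why: Enamine-mediated organocatalytic α-chlorination, in which the C2-symmetric pyrrolidine shields one enamine face and sets the (S)-C–Cl centre, while the neopentyl-type CHBr2 carbon is too hindered to be displaced by the enamine or the amine.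

Step 4
Reactants: 4 (2S)-4,4-dibromo-2-chloro-3,3-dimethylbutanal
Product: 5 (4S)-6,6-dibromo-4-chloro-5,5-dimethylhex-1-en-3-ol (C-3 epimers)
Conditions: vinylMgBr, THF, −78 °C; sat. aq NH4Cl at −78 °C
Reagents that add atoms: vinylmagnesium bromide, C=C[Mg]Br
Why: Grignard 1,2-addition to the very electrophilic α-chloroaldehyde at −78 °C should outrun halogen–magnesium exchange at CHBr2 and epimerisation of the aldehyde, and the carbinol configuration is irrelevant because it is oxidised next.

Step 5
Reactants: 5 (4S)-6,6-dibromo-4-chloro-5,5-dimethylhex-1-en-3-ol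
Product: 6 (4S)-6,6-dibromo-4-chloro-5,5-dimethylhex-1-en-3-one
Conditions: Dess–Martin periodinane, CH2Cl2, 0 °C to rt; used without storage
Reagents that add atoms: none
Why: Dess–Martin oxidation under near-neutral conditions should give the vinyl ketone without enolising the chlorine-bearing carbon.

Step 6
Reactants: 6 (4S)-6,6-dibromo-4-chloro-5,5-dimethylhex-1-en-3-one
Product: 9 (2S,4R)-4-bromo-2-chloro-3,3-dimethylcyclohexan-1-one, via α-bromoalkyl radical 7 (not isolated), via α-keto radical 8 (not isolated)
Conditions: Bu3SnH (1.05 equiv) and AIBN (0.1 equiv) added over 6 h to 6 (0.01 M), benzene, 80 °C; KF work-up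
Reagents that add atoms: none
Why: Bu3Sn• abstracts one bromine of the CHBr2 group and the α-bromoalkyl radical 7 adds to the terminal CH2 of the vinyl ketone to give the α-keto radical 8, which takes hydrogen from Bu3SnH and carries the chain; the closest known reaction type is the tin hydride-mediated endo cyclisation of haloalkyl vinyl ketones, here started from a geminal dihalide so that one halogen stays on the radical carbon. The cyclohexanone ring closes in the 6-endo-trig mode because the carbonyl carbon lies inside the forming ring: attack at the terminus is polarity-matched and gives the stabilised α-keto radical, whereas 5-exo attack at the α-carbon is strained and mismatched. The new C–Br stereocentre is controlled by the C–Cl centre: in the chair-like transition state chlorine prefers the pseudoaxial position (one gauche contact with the gem-dimethyl group instead of two, and no eclipsing with C=O), so bromine goes pseudoequatorial to avoid a syn-diaxial Br/Cl contact, which gives the trans (2S,4R) ketone. The step needs chemoselective abstraction at CHBr2 rather than at the α-keto C–Cl or at the single C–Br bond of the product, secured by the weaker geminal C–Br bond, one equivalent of hydride and slow addition; high dilution suppresses oligomerisation of the enone. The minor cis isomer should be removed by chromatography at this stage, before any later step could epimerise the chlorine-bearing carbon and so lead into the enantiomeric series.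

Step 7
Reactants: 9 (2S,4R)-4-bromo-2-chloro-3,3-dimethylcyclohexan-1-one
Product: 11 (2S,4R,6S)-4-bromo-2-chloro-6-hydroxy-3,3-dimethylcyclohexan-1-one, via trimethylsilyl enol ether 10 (not isolated)
Conditions: TMSOTf, Et3N, CH2Cl2, −78 to 0 °C; then mCPBA, hexane/CH2Cl2, −20 °C; then 1 M HCl, THF, 0 °C
Reagents that add atoms: meta-chloroperoxybenzoic acid, OOC(=O)c1cccc(Cl)c1
Why: Rubottom oxidation, in which soft enolisation takes the accessible CH2 hydrogens rather than the hindered C–H next to chlorine, and the peracid attacks the nucleophilic enol ether carbon from the face opposite the pseudoaxial chlorine (1,3 to that carbon), which places the new hydroxyl cis to bromine and equatorial (6S).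

Step 8
Reactants: 11 (2S,4R,6S)-4-bromo-2-chloro-6-hydroxy-3,3-dimethylcyclohexan-1-one
Product: 12 (2S,4R,6S)-4-bromo-6-chloro-1-ethenyl-5,5-dimethylcyclohexane-1,2-diol (C-1 epimers)
Conditions: vinylMgBr (3 equiv), THF, −78 to −40 °C; sat. aq NH4Cl at −78 °C
Reagents that add atoms: vinylmagnesium bromide, C=C[Mg]Br
Why: Chelation-assisted Grignard addition to an α-alkoxido ketone (the first equivalent only removes the hydroxyl proton) should be clean because no ester is present yet; the new carbinol centre becomes sp2 in step 10, and the cold quench keeps the alkoxide from displacing the neighbouring chloride.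

Step 9
Reactants: 12 (2S,4R,6S)-4-bromo-6-chloro-1-ethenyl-5,5-dimethylcyclohexane-1,2-diol
Product: 13 (1S,3S,5R)-5-bromo-3-chloro-2-ethenyl-2-hydroxy-4,4-dimethylcyclohexyl acetate (C-2 epimers)
Conditions: Ac2O, pyridine, DMAP (cat.), CH2Cl2, 0 °C
Reagents that add atoms: acetic anhydride, CC(=O)OC(C)=O
Why: Acylation should discriminate the secondary hydroxyl from the hindered tertiary allylic one.

Step 10
Reactants: 13 (1S,3S,5R)-5-bromo-3-chloro-2-ethenyl-2-hydroxy-4,4-dimethylcyclohexyl acetate
Product: 14 (1S,3R,5R)-5-bromo-2-[(Z)-2-bromoethylidene]-3-chloro-4,4-dimethylcyclohexyl acetate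
Conditions: PBr3 (0.4 equiv), Et2O, −10 to 0 °C
Reagents that add atoms: phosphorus tribromide, BrP(Br)Br
Why: Allylic transposition of a tertiary vinyl carbinol with PBr3 (SN2'), in which bromide enters at the vinyl terminus and the allylic bromide should equilibrate to the Z isomer, where CH2Br lies on the side of the ring carbon whose chlorine is axial and so avoids allylic 1,3-strain with the equatorial acetate.

**Compound list**

1 | 2,2-dimethylpent-4-enal | O=CC(C)(C)CC=C | starting material
2 | 5,5-dibromo-4,4-dimethylpent-1-ene | BrC(Br)C(C)(C)CC=C | intermediate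
3 | 4,4-dibromo-3,3-dimethylbutanal | BrC(Br)C(C)(C)CC=O | intermediate
4 | (2S)-4,4-dibromo-2-chloro-3,3-dimethylbutanal | BrC(Br)C(C)(C)[C@H](Cl)C=O | intermediate
5 | (4S)-6,6-dibromo-4-chloro-5,5-dimethylhex-1-en-3-ol (C-3 epimers) | BrC(Br)C(C)(C)[C@H](Cl)C(O)C=C | intermediate
6 | (4S)-6,6-dibromo-4-chloro-5,5-dimethylhex-1-en-3-one | BrC(Br)C(C)(C)[C@H](Cl)C(=O)C=C | intermediate
7 | (3S)-1-bromo-3-chloro-2,2-dimethyl-4-oxohex-5-en-1-yl radical | Br[CH]C(C)(C)[C@H](Cl)C(=O)C=C | intermediate
8 | (3S,5R)-5-bromo-3-chloro-4,4-dimethyl-2-oxocyclohexyl radical | [CH]1C[C@@H](Br)C(C)(C)[C@H](Cl)C1=O | intermediate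
9 | (2S,4R)-4-bromo-2-chloro-3,3-dimethylcyclohexan-1-one | C1C[C@@H](Br)C(C)(C)[C@H](Cl)C1=O | intermediate
10 | {[(4R,6S)-4-bromo-6-chloro-5,5-dimethylcyclohex-1-en-1-yl]oxy}(trimethyl)silane | C1C[C@@H](Br)C(C)(C)[C@H](Cl)C=1O[Si](C)(C)C | intermediate
11 | (2S,4R,6S)-4-bromo-2-chloro-6-hydroxy-3,3-dimethylcyclohexan-1-one | O[C@H]1C[C@@H](Br)C(C)(C)[C@H](Cl)C1=O | intermediate
12 | (2S,4R,6S)-4-bromo-6-chloro-1-ethenyl-5,5-dimethylcyclohexane-1,2-diol (C-1 epimers) | O[C@H]1C[C@@H](Br)C(C)(C)[C@H](Cl)C1(O)C=C | intermediate
13 | (1S,3S,5R)-5-bromo-3-chloro-2-ethenyl-2-hydroxy-4,4-dimethylcyclohexyl acetate (C-2 epimers) | CC(=O)O[C@H]1C[C@@H](Br)C(C)(C)[C@H](Cl)C1(O)C=C | intermediate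
14 | (1S,3R,5R)-5-bromo-2-[(Z)-2-bromoethylidene]-3-chloro-4,4-dimethylcyclohexyl acetate | CC(=O)O[C@H]1C[C@@H](Br)C(C)(C)[C@H](Cl)/C1=C\CBr | target

**Step count and risks**

Total step count: 10. Longest linear sequence: 10 steps (the route is fully linear).

Step 6 (key step). What may go wrong: hydrogen transfer to radical 7 before it cyclises, abstraction of the α-keto chlorine, over-reduction of the product bromide, oligomerisation of the unsubstituted vinyl ketone, or weak Br/Cl diastereoselection. The fallback redesigns the acceptor with a temporary silicon group and sets out from 4. Addition of [1-(trimethylsilyl)ethenyl]magnesium bromide (THF, −78 °C) should give (4S)-6,6-dibromo-4-chloro-5,5-dimethyl-2-(trimethylsilyl)hex-1-en-3-ol F1. Dess–Martin oxidation should then give (4S)-6,6-dibromo-4-chloro-5,5-dimethyl-2-(trimethylsilyl)hex-1-en-3-one F2, an α-silyl enone that resists oligomerisation and can only be attacked at its CH2 terminus. The same tin hydride chain, or (Me3Si)3SiH as a slower hydrogen donor, should close the ring to (2S,4R)-4-bromo-2-chloro-3,3-dimethyl-6-(trimethylsilyl)cyclohexan-1-one F3. The thermal 1,3 carbon-to-oxygen silyl shift of this α-silyl ketone (Brook-type, toluene, 110 °C) should give silyl enol ether 10 regiospecifically; the route is rejoined at 10, which is oxidised as in step 7.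

Step 7. What may go wrong: enolisation towards the chlorine-bearing carbon, oxidation of the enol ether from the face syn to chlorine, or acyloin-type isomerisation of the hydroxy ketone. The fallback brings the oxygen in after the vinyl group, through a vinyl epoxide, and sets out from 9. VinylMgBr with CeCl3 (THF, −78 °C) should give (2S,4R)-4-bromo-2-chloro-1-ethenyl-3,3-dimethylcyclohexan-1-ol F4. Dehydration with Burgess reagent (benzene, 50 °C) towards the CH2 side should give (4R,6R)-4-bromo-6-chloro-1-ethenyl-5,5-dimethylcyclohex-1-ene F5. mCPBA (CH2Cl2, NaHCO3, 0 °C) should epoxidise the trisubstituted ring alkene anti to the pseudoaxial allylic chlorine to give (1S,2S,4R,6S)-4-bromo-2-chloro-1-ethenyl-3,3-dimethyl-7-oxabicyclo[4.1.0]heptane F6. LiBr with AcOH (THF, 0 °C) should open it in the SN2' sense, with equilibration of the allylic bromide, to (1S,3R,5R)-5-bromo-2-[(Z)-2-bromoethylidene]-3-chloro-4,4-dimethylcyclohexan-1-ol F7. Acetylation (AcCl, 2,4,6-collidine, CH2Cl2, 0 °C) returns to the route at 14.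

Step 10. What may go wrong: ionisation of the activated tertiary allylic alcohol followed by elimination to a diene, transfer of the neighbouring acetate through an acetoxonium ion, or incomplete equilibration of the alkene geometry. The fallback transposes oxygen first and brominates second, and sets out from 13. Re2O7 (cat., Et2O, 0 °C) should effect the 1,3-transposition of the tertiary allylic alcohol to the thermodynamically preferred primary allylic alcohol (1S,3R,5R)-5-bromo-3-chloro-2-[(Z)-2-hydroxyethylidene]-4,4-dimethylcyclohexyl acetate F8. The Appel reaction (CBr4, PPh3, CH2Cl2, 0 °C) then converts it into 14, where the route is rejoined.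

**Further compounds**

F1 | step 6 | (4S)-6,6-dibromo-4-chloro-5,5-dimethyl-2-(trimethylsilyl)hex-1-en-3-ol | BrC(Br)C(C)(C)[C@H](Cl)C(O)C(=C)[Si](C)(C)C
F2 | step 6 | (4S)-6,6-dibromo-4-chloro-5,5-dimethyl-2-(trimethylsilyl)hex-1-en-3-one | BrC(Br)C(C)(C)[C@H](Cl)C(=O)C(=C)[Si](C)(C)C
F3 | step 6 | (2S,4R)-4-bromo-2-chloro-3,3-dimethyl-6-(trimethylsilyl)cyclohexan-1-one | C[Si](C)(C)C1C[C@@H](Br)C(C)(C)[C@H](Cl)C1=O
F4 | step 7 | (2S,4R)-4-bromo-2-chloro-1-ethenyl-3,3-dimethylcyclohexan-1-ol | C1C[C@@H](Br)C(C)(C)[C@H](Cl)C1(O)C=C
F5 | step 7 | (4R,6R)-4-bromo-6-chloro-1-ethenyl-5,5-dimethylcyclohex-1-ene | C1C[C@@H](Br)C(C)(C)[C@H](Cl)C=1C=C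
F6 | step 7 | (1S,2S,4R,6S)-4-bromo-2-chloro-1-ethenyl-3,3-dimethyl-7-oxabicyclo[4.1.0]heptane | O1[C@H]2C[C@@H](Br)C(C)(C)[C@H](Cl)[C@@]12C=C
F7 | step 7 | (1S,3R,5R)-5-bromo-2-[(Z)-2-bromoethylidene]-3-chloro-4,4-dimethylcyclohexan-1-ol | O[C@H]1C[C@@H](Br)C(C)(C)[C@H](Cl)/C1=C\CBr
F8 | step 10 | (1S,3R,5R)-5-bromo-3-chloro-2-[(Z)-2-hydroxyethylidene]-4,4-dimethylcyclohexyl acetate | CC(=O)O[C@H]1C[C@@H](Br)C(C)(C)[C@H](Cl)/C1=C\CO
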